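Ring A (C4a, C5–C8, C8a) is a phloroglucinol with three unlike oxygens (the ring C ether O1 on C8a, OMe on C5, free OH on C7) and a prenyl group on C6 between two of them. Instead of substituting an arene, ring A is built by a thermal cyclobutenone–ynol ether benzannulation that forms C4a–C8a and C5–C6 and closes the ring at C8–C8a, so each oxygen arrives from a different component. The partners are a 3-silyloxy-2-prenylcyclobutenone and a methoxyalkyne that already carries C4 as a silylated carbinol, C3 with ring B and C2 as a methylene. Silanol loss then gives an ortho-quinone methide whose oxa-6π closure forms ring C.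

Key step: step 10

Remark: the carbinol carbon formed in step 9 is the only stereocentre on the route; it is carried as the racemate and becomes trigonal in step 11, so the achiral target needs no stereocontrol.
Remark: ketene is assumed to be generated on demand by pyrolysis of acetone and passed in as a gas.

Step 1
Reactants: 1 ethoxyacetylene; 2 1-bromo-3-methylbut-2-ene
Product: 3 1-ethoxy-5-methylhex-4-en-1-yne
Conditions: n-BuLi, THF, −78 °C; DMPU, then 2, −78 °C to rt
Reagents that add atoms: none
Why: Lithium ethoxyacetylide is alkylated by the primary allylic bromide (SN2 alkylation of an acetylide), the polar cosolvent making the acetylide reactive enough and attack at the unhindered CH2 terminus avoiding the SN2' isomer.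

Step 2
Reactants: 3 1-ethoxy-5-methylhex-4-en-1-yne
Product: 4 3-ethoxy-2-(3-methylbut-2-enyl)cyclobut-2-en-1-one
Conditions: CH2=C=O (gas, excess), CH2Cl2, 0 °C to rt
Reagents that add atoms: ketene, C=C=O
Why: Ketene–ynol ether (2+2) cycloaddition in which the nucleophilic alkyne carbon remote from OEt bonds to the ketene carbonyl carbon, placing prenyl on C2 and OEt on C3, while the isolated trisubstituted alkene does not compete.

Step 3
Reactants: 4 3-ethoxy-2-(3-methylbut-2-enyl)cyclobut-2-en-1-one
Product: 5 3-hydroxy-2-(3-methylbut-2-enyl)cyclobut-2-en-1-one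
Conditions: 1 M HCl, THF, 0 °C to rt
Reagents that add atoms: water, O
Why: Acid hydrolysis of a vinylogous ester by conjugate addition of water and loss of ethanol gives the vinylogous acid (enol of the cyclobutane-1,3-dione), cold dilute acid being too weak to hydrate the trisubstituted alkene or add the enol across it.

Step 4
Reactants: 5 3-hydroxy-2-(3-methylbut-2-enyl)cyclobut-2-en-1-one
Product: 6 2-(3-methylbut-2-enyl)-3-(triisopropylsilyloxy)cyclobut-2-en-1-one
Conditions: TIPSOTf, Et3N, CH2Cl2, −78 to 0 °C
Reagents that add atoms: triisopropylsilyl trifluoromethanesulfonate, CC(C)[Si](OS(=O)(=O)C(F)(F)F)(C(C)C)C(C)C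
Why: O-silylation of the acidic enol with a silyl triflate and amine base gives one vinylogous silyl ester because the two oxygens of the dione are equivalent, and the bulky triisopropylsilyl group makes it stable to handling and to the heat of step 10.

Step 5
Reactants: 7 2,4-dihydroxyacetophenone
Product: 8 2,4-bis(tert-butyldimethylsilyloxy)acetophenone
Conditions: TBSCl (2.5 equiv), imidazole, DMF, rt to 40 °C
Reagents that add atoms: tert-butyldimethylsilyl chloride, CC(C)(C)[Si](C)(C)Cl
Why: Standard silyl ether formation from phenols (silyl chloride with imidazole), gentle warming bringing in the hydrogen-bonded ortho hydroxyl.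

Step 6
Reactants: 8 2,4-bis(tert-butyldimethylsilyloxy)acetophenone
Product: 9 2,4-bis(tert-butyldimethylsilyloxy)-1-(prop-1-en-2-yl)benzene
Conditions: Ph3PCH3Br, KOtBu, THF, 0 °C to rt
Reagents that add atoms: methyltriphenylphosphonium bromide, C[P+](c1ccccc1)(c1ccccc1)c1ccccc1.[Br-]
Why: Wittig methylenation of an aryl methyl ketone with the non-stabilised ylide, to which aryl silyl ethers are inert.

Step 7
Reactants: 9 2,4-bis(tert-butyldimethylsilyloxy)-1-(prop-1-en-2-yl)benzene
Product: 10 2-[2,4-bis(tert-butyldimethylsilyloxy)phenyl]prop-2-enal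
Conditions: SeO2, 1,4-dioxane, 80 °C
Reagents that add atoms: selenium dioxide, O=[Se]=O
Why: Riley allylic oxidation (ene reaction at the only allylic position, 2,3-sigmatropic shift, then oxidation of the allylic alcohol) gives the 2-arylacrolein as known for alpha-methylstyrenes, and the aldehyde is used at once because it polymerises on standing.

Step 8
Reactants: 11 trichloroethylene
Product: 13 (E)-1,2-dichloro-1-methoxyethene, via dichloroacetylene 12 (not isolated)
Conditions: KH, MeOH, THF, 0 °C; then 11, −50 °C to rt; distillation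
Reagents that add atoms: methanol, CO
Why: Potassium methoxide dehydrochlorinates trichloroethylene to dichloroacetylene, across which methanol adds anti under base catalysis (nucleophilic addition to a haloalkyne, the usual route to 1,2-dichlorovinyl ethers), the explosive intermediate being kept in solution under argon.

Step 9
Reactants: 13 (E)-1,2-dichloro-1-methoxyethene; 10 2-[2,4-bis(tert-butyldimethylsilyloxy)phenyl]prop-2-enal
Product: 17 4-[2,4-bis(tert-butyldimethylsilyloxy)phenyl]-1-methoxy-3-(triethylsilyloxy)pent-4-en-1-yne, via chloro(methoxy)acetylene 14 (not isolated), via lithium methoxyacetylide 15 (not isolated), via lithium alkoxide 16 (not isolated)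
Conditions: 13 (1.3 equiv), n-BuLi (2.6 equiv), THF, −78 to −40 °C; 10, −78 °C; TESCl, −78 to 0 °C; aq NaHCO3
Reagents that add atoms: chlorotriethylsilane, CC[Si](CC)(CC)Cl
Why: Dehydrochlorination and chlorine–lithium exchange give the lithium alkoxyacetylide, which adds 1,2 to the enal (acetylide addition to an aldehyde), and the alkoxide is silylated in the same flask so that the hydroxy ynol ether, prone to Meyer–Schuster rearrangement, is never handled; the new carbinol stereocentre forms as the racemate, which suffices because it is erased in step 11.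

Step 10
Reactants: 6 2-(3-methylbut-2-enyl)-3-(triisopropylsilyloxy)cyclobut-2-en-1-one; 17 4-[2,4-bis(tert-butyldimethylsilyloxy)phenyl]-1-methoxy-3-(triethylsilyloxy)pent-4-en-1-yne
Product: 22 2-{2-[2,4-bis(tert-butyldimethylsilyloxy)phenyl]-1-(triethylsilyloxy)prop-2-enyl}-3-methoxy-4-(3-methylbut-2-enyl)-5-(triisopropylsilyloxy)phenol, via vinylketene 18 (not isolated), via vinylcyclobutenone 19 (not isolated), via dienylketene 20 (not isolated), via cyclohexadienone 21 (not isolated)
Conditions: 17 (1.2 equiv), toluene (0.3 M), 80 °C, then 110 °C, argon, sealed tube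
Reagents that add atoms: none
Why: Heating opens 6 by 4π electrocyclic ring opening to vinylketene 18, whose electrophilic carbonyl carbon is attacked by the alkyne carbon of 17 remote from OMe in a (2+2) cycloaddition that forms C4a–C8a and C5–C6 and gives 4-vinylcyclobutenone 19. Cyclobutenone 19 reopens (4π) to dienylketene 20, and ring A closes by thermal 6π electrocyclisation that re-forms C8–C8a, cyclohexadienone 21 then tautomerising to phenol 22. The closest known reaction type is the Danheiser benzannulation of cyclobutenones with alkoxyalkynes to 2-substituted 3-alkoxyphenols, and oxygen-substituted cyclobutenones are known to open to vinylketenes in this temperature range. No stereocentre is created, and the racemic carbinol carbon is a spectator. The step needs the regiochemistry of the ketene–alkyne union and a preference for the alkyne over the styrene and prenyl alkenes, and both follow from the polarised, strongly nucleophilic ynol ether, whose carbon beta to OMe bonds to the ketene carbon. The ketene oxygen thus becomes the free C8a hydroxyl, the ynol ether oxygen the C5 OMe and the silyloxy oxygen O7, and a methyl ynol ether cannot fragment by retro-ene loss of an alkene at this temperature.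

Step 11
Reactants: 22 2-{2-[2,4-bis(tert-butyldimethylsilyloxy)phenyl]-1-(triethylsilyloxy)prop-2-enyl}-3-methoxy-4-(3-methylbut-2-enyl)-5-(triisopropylsilyloxy)phenol
Product: 24 3-[2,4-bis(tert-butyldimethylsilyloxy)phenyl]-5-methoxy-6-(3-methylbut-2-enyl)-7-(triisopropylsilyloxy)-2H-chromene, via ortho-quinone methide 23 (not isolated)
Conditions: PPTS (10 mol %), toluene, 60 °C
Reagents that add atoms: none
Why: Acid-assisted loss of triethylsilanol from the doubly activated (benzylic to electron-rich ring A, allylic) silyl ether beside the free C8a hydroxyl gives the ortho-quinone methide, whose oxa-6π electrocyclisation forms O1–C2 and ring C (the known dehydrative cyclisation of 2-(1-oxyallyl)phenols to 2H-chromenes); with O7 and the ring B oxygens still silylated, only this quinone methide can form and the prenyl group has no free ortho hydroxyl to add to.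

Step 12
Reactants: 24 3-[2,4-bis(tert-butyldimethylsilyloxy)phenyl]-5-methoxy-6-(3-methylbut-2-enyl)-7-(triisopropylsilyloxy)-2H-chromene
Product: 25 dehydroglyasperin C
Conditions: TBAF, AcOH (1:1, 3.5 equiv), THF, 0 °C to rt, argon
Reagents that add atoms: none
Why: Fluoride cleavage of the three aryl silyl ethers, buffered with acetic acid so that neither phenoxide (air oxidation) nor strong acid (chroman formation from the C6 prenyl group and the C7 hydroxyl) is present, the chromene and prenyl alkenes being inert to fluoride.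

Compound list
1 | ethoxyacetylene | CCOC#C | starting material
2 | 1-bromo-3-methylbut-2-ene | CC(C)=CCBr | starting material
3 | 1-ethoxy-5-methylhex-4-en-1-yne | CCOC#CCC=C(C)C | intermediate
4 | 3-ethoxy-2-(3-methylbut-2-enyl)cyclobut-2-en-1-one | CCOC1=C(CC=C(C)C)C(=O)C1 | intermediate
5 | 3-hydroxy-2-(3-methylbut-2-enyl)cyclobut-2-en-1-one (enol of 2-prenylcyclobutane-1,3-dione) | O=C1CC(O)=C1CC=C(C)C | intermediate
6 | 2-(3-methylbut-2-enyl)-3-(triisopropylsilyloxy)cyclobut-2-en-1-one | O=C1CC(O[Si](C(C)C)(C(C)C)C(C)C)=C1CC=C(C)C | intermediate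
7 | 2,4-dihydroxyacetophenone | CC(=O)c1ccc(O)cc1O | starting material
8 | 2,4-bis(tert-butyldimethylsilyloxy)acetophenone | CC(=O)c1ccc(O[Si](C)(C)C(C)(C)C)cc1O[Si](C)(C)C(C)(C)C | intermediate
9 | 2,4-bis(tert-butyldimethylsilyloxy)-1-(prop-1-en-2-yl)benzene | CC(=C)c1ccc(O[Si](C)(C)C(C)(C)C)cc1O[Si](C)(C)C(C)(C)C | intermediate
10 | 2-[2,4-bis(tert-butyldimethylsilyloxy)phenyl]prop-2-enal | O=CC(=C)c1ccc(O[Si](C)(C)C(C)(C)C)cc1O[Si](C)(C)C(C)(C)C | intermediate
11 | trichloroethylene | ClC=C(Cl)Cl | starting material
12 | dichloroacetylene (formed in the flask, step 8) | ClC#CCl | intermediate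
13 | (E)-1,2-dichloro-1-methoxyethene | Cl/C(OC)=C/Cl | intermediate
14 | chloro(methoxy)acetylene (formed in the flask, step 9) | COC#CCl | intermediate
15 | lithium methoxyacetylide (formed in the flask, step 9) | [Li]C#COC | intermediate
16 | lithium 2-[2,4-bis(tert-butyldimethylsilyloxy)phenyl]-5-methoxypent-1-en-4-yn-3-olate, racemic (formed in the flask, step 9) | [Li]OC(C#COC)C(=C)c1ccc(O[Si](C)(C)C(C)(C)C)cc1O[Si](C)(C)C(C)(C)C | intermediate
17 | 4-[2,4-bis(tert-butyldimethylsilyloxy)phenyl]-1-methoxy-3-(triethylsilyloxy)pent-4-en-1-yne, racemic | COC#CC(O[Si](CC)(CC)CC)C(=C)c1ccc(O[Si](C)(C)C(C)(C)C)cc1O[Si](C)(C)C(C)(C)C | intermediate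
18 | 2-(3-methylbut-2-enyl)-3-(triisopropylsilyloxy)buta-1,3-dien-1-one, the vinylketene (formed in the flask, step 10) | O=C=C(CC=C(C)C)C(=C)O[Si](C(C)C)(C(C)C)C(C)C | intermediate
19 | 2-{2-[2,4-bis(tert-butyldimethylsilyloxy)phenyl]-1-(triethylsilyloxy)prop-2-enyl}-3-methoxy-4-(3-methylbut-2-enyl)-4-[1-(triisopropylsilyloxy)vinyl]cyclobut-2-en-1-one, mixture of diastereomers (formed in the flask, step 10) | O=C1C(C(O[Si](CC)(CC)CC)C(=C)c2ccc(O[Si](C)(C)C(C)(C)C)cc2O[Si](C)(C)C(C)(C)C)=C(OC)C1(CC=C(C)C)C(=C)O[Si](C(C)C)(C(C)C)C(C)C | intermediate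
20 | dienylketene with the ketene and silyloxyvinyl groups cis on the central C=C, racemic (formed in the flask, step 10) | O=C=C(C(O[Si](CC)(CC)CC)C(=C)c1ccc(O[Si](C)(C)C(C)(C)C)cc1O[Si](C)(C)C(C)(C)C)/C(OC)=C(\C(=C)O[Si](C(C)C)(C(C)C)C(C)C)CC=C(C)C | intermediate
21 | 2-{2-[2,4-bis(tert-butyldimethylsilyloxy)phenyl]-1-(triethylsilyloxy)prop-2-enyl}-3-methoxy-4-(3-methylbut-2-enyl)-5-(triisopropylsilyloxy)cyclohexa-2,4-dien-1-one, racemic (formed in the flask, step 10) | O=C1CC(O[Si](C(C)C)(C(C)C)C(C)C)=C(CC=C(C)C)C(OC)=C1C(O[Si](CC)(CC)CC)C(=C)c2ccc(O[Si](C)(C)C(C)(C)C)cc2O[Si](C)(C)C(C)(C)C | intermediate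
22 | 2-{2-[2,4-bis(tert-butyldimethylsilyloxy)phenyl]-1-(triethylsilyloxy)prop-2-enyl}-3-methoxy-4-(3-methylbut-2-enyl)-5-(triisopropylsilyloxy)phenol, racemic | Oc1cc(O[Si](C(C)C)(C(C)C)C(C)C)c(CC=C(C)C)c(OC)c1C(O[Si](CC)(CC)CC)C(=C)c2ccc(O[Si](C)(C)C(C)(C)C)cc2O[Si](C)(C)C(C)(C)C | intermediate
23 | (6Z)-6-{2-[2,4-bis(tert-butyldimethylsilyloxy)phenyl]prop-2-enylidene}-5-methoxy-4-(3-methylbut-2-enyl)-3-(triisopropylsilyloxy)cyclohexa-2,4-dien-1-one, the ortho-quinone methide (formed in the flask, step 11) | O=C1C=C(O[Si](C(C)C)(C(C)C)C(C)C)C(CC=C(C)C)=C(OC)/C1=C/C(=C)c2ccc(O[Si](C)(C)C(C)(C)C)cc2O[Si](C)(C)C(C)(C)C | intermediate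
24 | 3-[2,4-bis(tert-butyldimethylsilyloxy)phenyl]-5-methoxy-6-(3-methylbut-2-enyl)-7-(triisopropylsilyloxy)-2H-chromene | COc1c2c(cc(O[Si](C(C)C)(C(C)C)C(C)C)c1CC=C(C)C)OCC(c3ccc(O[Si](C)(C)C(C)(C)C)cc3O[Si](C)(C)C(C)(C)C)=C2 | intermediate
25 | dehydroglyasperin C, 3-(2,4-dihydroxyphenyl)-5-methoxy-6-(3-methylbut-2-enyl)-2H-chromen-7-ol (no stereocentre) | COc1c2c(cc(O)c1CC=C(C)C)OCC(c1ccc(O)cc1O)=C2 | target

Total step count: 12. Longest linear sequence: 7 steps (5, 6, 7, 9, 10, 11, 12).

Steps most likely to fail

1. Step 10. The cycloaddition at the branched, silyloxy-bearing propargylic carbon may be slow, so that the vinylketene is lost to dimerisation or to acylation of the product phenol, or the silylated carbinol may ionise at the reaction temperature. The fallback sets out from 6 and 15, uses 10, and comes back at 24. It makes ring A at an unhindered alkyne and attaches C4 afterwards. Lithium methoxyacetylide 15, made from 13 as in step 9, is quenched with water and the volatile methoxyacetylene F1 is distilled into toluene. Heating F1 with 6 in a sealed tube at 80 °C should give, by the same benzannulation, 3-methoxy-4-(3-methylbut-2-enyl)-5-(triisopropylsilyloxy)phenol F2, in which C4a still carries hydrogen. The bromomagnesium phenolate of F2 (EtMgBr, toluene) is then condensed with aldehyde 10. Chelation-directed ortho-hydroxyalkylation at the position flanked by OMe, the other ortho position being screened by the triisopropylsilyloxy group, gives 2-{2-[2,4-bis(tert-butyldimethylsilyloxy)phenyl]-1-hydroxyprop-2-enyl}-3-methoxy-4-(3-methylbut-2-enyl)-5-(triisopropylsilyloxy)phenol F3. On warming, F3 loses water to quinone methide 23, which closes to chromene 24.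

2. Step 7. Selenium-mediated over-oxidation of the electron-rich styrene, partial loss of aryl silyl groups in hot dioxane, or polymerisation of the enal during isolation may erode the yield. The fallback sets out from ketone 8, bypasses 9, and comes back at 10. Dimethylsulfonium methylide (Me3SI, n-BuLi, THF, −10 °C; Corey–Chaykovsky epoxidation) converts 8 into 2-[2,4-bis(tert-butyldimethylsilyloxy)phenyl]-2-methyloxirane F4. LiNEt2 in Et2O isomerises the epoxide, by deprotonation of the methyl group, to 2-[2,4-bis(tert-butyldimethylsilyloxy)phenyl]prop-2-en-1-ol F5, which can be stored. MnO2 in CH2Cl2 then oxidises the allylic alcohol to aldehyde 10 immediately before step 9.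

3. Step 2. Ketene gas may oligomerise faster than it is captured, giving incomplete conversion and a difficult separation from diketene-derived material. The fallback sets out from ynol ether 3 and comes back at 4. Dichloroketene generated in the flask (Cl2CHCOCl, Et3N, Et2O, 0 °C) is far more electrophilic and should add to 3 with the same regiochemistry to give 4,4-dichloro-3-ethoxy-2-(3-methylbut-2-enyl)cyclobut-2-en-1-one F6. Reductive dechlorination with Zn dust (AcOH, TMEDA, EtOH, 0 °C) then returns 4.

Further compounds
F1 | step 10 | methoxyacetylene | COC#C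
F2 | step 10 | 3-methoxy-4-(3-methylbut-2-enyl)-5-(triisopropylsilyloxy)phenol | COc1cc(O)cc(O[Si](C(C)C)(C(C)C)C(C)C)c1CC=C(C)C
F3 | step 10 | 2-{2-[2,4-bis(tert-butyldimethylsilyloxy)phenyl]-1-hydroxyprop-2-enyl}-3-methoxy-4-(3-methylbut-2-enyl)-5-(triisopropylsilyloxy)phenol, racemic | Oc1cc(O[Si](C(C)C)(C(C)C)C(C)C)c(CC=C(C)C)c(OC)c1C(O)C(=C)c2ccc(O[Si](C)(C)C(C)(C)C)cc2O[Si](C)(C)C(C)(C)C
F4 | step 7 | 2-[2,4-bis(tert-butyldimethylsilyloxy)phenyl]-2-methyloxirane, racemic | CC1(CO1)c2ccc(O[Si](C)(C)C(C)(C)C)cc2O[Si](C)(C)C(C)(C)C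
F5 | step 7 | 2-[2,4-bis(tert-butyldimethylsilyloxy)phenyl]prop-2-en-1-ol | OCC(=C)c1ccc(O[Si](C)(C)C(C)(C)C)cc1O[Si](C)(C)C(C)(C)C
F6 | step 2 | 4,4-dichloro-3-ethoxy-2-(3-methylbut-2-enyl)cyclobut-2-en-1-one | CCOC1=C(CC=C(C)C)C(=O)C1(Cl)Cl
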